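## The problem

Cerosilin B 15 is a flavone: a benzo ring A and a pyran-4-one ring C share the C4a–C8a bond, and ring B, a 3,4,5-trimethoxyphenyl group, sits on C2. The molecule has no stereocentre, so the difficulty lies in regiochemistry and in what the finished chromone tolerates. Ring A carries four contiguous substituents (O1 on C8a, the carbonyl carbon on C4a, methoxy groups on C5 and C6) and leaves C7 and C8 free. Electrophilic substitution does not deliver this pattern: 3,4-dimethoxyphenol 1 reacts at the ortho position para to a methoxy group, not at the position flanked by two oxygens where C4 must be attached. The C5 methoxy group lies peri to the C4 carbonyl and is the first ether lost to Lewis acids such as BBr3 or AlCl3 and to hot HBr. The pyranone is opened at C2 by hydroxide and amines, and the C2–C3 double bond can be reduced, so late steps must be neutral or use only bulky, weakly nucleophilic bases. The feature the plan exploits is C3: it is the only ring C atom that carries nothing but hydrogen, and it sits between C2 (which holds O1 and ring B) and the C4 carbonyl. If C3 is taken out, C2 and C4 join to form the C2–C3 enol ether bond of a 2-arylbenzofuran-3-ol, and a one-carbon unit with a leaving group can be inserted into exactly that bond.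

## Retrosynthesis

**From 15 to 14.** No skeletal bond is cut; C3–H is exchanged for C3–Br. The one-carbon unit of the key step must bring a leaving group, or the cyclopropane it forms would not open, so a halogen ends up on C3 of the 3-bromoflavone 14 and must be removed last. Bromine is preferred to chlorine because bromide ionises more easily in the opening and because a vinyl C–Br bond next to a carbonyl is removed under neutral palladium catalysis. The forward step must reduce that bond only and leave the C2–C3 double bond and the five methyl ethers alone.

**From 14 to 10 and 11.** Both bonds to C3 are cut (C2–C3 and C3–C4) and C2 is joined to C4, which turns ring C into the furan ring of the 3-siloxybenzofuran 10; C3 itself becomes bromoform 11. The neighbouring cuts of ring C (O1–C2 by cyclodehydration of a 1,3-diketone, or C3–C4 by acylation) all lead back to an ortho-hydroxyaryl ketone and an open chain. The cut chosen removes a single unsubstituted atom and keeps both oxygen functions of ring C on a fully aromatic bicycle. Compound 10 has one ring atom fewer, no electrophilic site, and is one ring closure away from an open-chain ester. The forward reaction must add the carbene from 11 to the enol ether bond and nothing else, open the adduct 12 across the shared bond to the flavylium ion 13, and keep the silyl ether intact until the carbene has added; a bulky silyl group is chosen for that reason.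

**From 10 to 8.** The benzofuran C2–C3 bond (benzylic carbon to the former ester carbon) and the O–Si bond are cut. The other cut of the furan ring, O1–C2, would need an alpha-halogenated deoxybenzoin that is no easier to reach in this substitution pattern. The chosen cut forms the C–C bond intramolecularly, five-membered, between a benzylic ether carbanion and an ortho ester, and ends in the aromatic enolate 9, which drives the equilibrium and is silylated on oxygen in the same flask. The precursor 8 is an open-chain ether ester. The forward step needs benzylic deprotonation to outrun attack on the hindered ester, and the air-sensitive protonated form of 9 must never be handled.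

**From 8 to 6 and 7.** The benzylic C–O bond is cut, separating ring B with its benzylic carbon, the purchased benzyl chloride 7, from the ring A phenol 6. This is an ether synthesis between a phenol and a primary benzylic chloride; the only demand is O-alkylation of a phenol hydrogen-bonded to the neighbouring ester.

**From 6 to 1.** The aryl–carbonyl bond is cut. It lies between two oxygen-bearing carbons, the position that electrophilic carboxylation of 1 avoids and that directed ortho-lithiation prefers. The methoxymethyl ether 2 is lithiated between its acetal oxygen and the adjacent methoxy group to give the aryllithium 4, which is acylated with methyl chloroformate 3 to the ester 5; mild acid then frees the phenol 6. The methoxymethyl group is the strongest director on the ring, cooperates with the neighbouring methoxy group, and comes off without touching the ester. The forward steps need lithiation at the doubly flanked position and a single acylation of 4.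

## Roads not taken

Alternative 1: Ring C would be closed last at the O1–C8a bond. The cut leads to the open-chain diketone 1-(3-hydroxy-2-methoxyphenyl)-3-(3,4,5-trimethoxyphenyl)propane-1,3-dione A2, whose ring A has no oxygen at the future C8a. Anodic oxidation of the phenol of A2 in a fluorinated alcohol would give a phenoxonium ion; the enol oxygen would add to the carbon para to the phenol oxygen, and proton loss would give 6-hydroxy-5-methoxy-2-(3,4,5-trimethoxyphenyl)-4H-chromen-4-one A1. Compound A1 is one O-methylation from 15.
- Merits: the fourth ring A substituent is introduced by C–H functionalisation, so no directed lithiation, protecting group or halogen detour is needed. The sequence from a benzoate to 15 is shorter on paper than the chosen one.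
- Weak points: the tethered enol oxygen reaches two electrophilic carbons through a six-membered transition state. One is the wanted para carbon; the other is the ortho carbon bearing the methoxy group, where ipso attack gives a quinone ketal that cannot rearomatise to A1.
- A1 is a para-oxygenated phenol and easier to oxidise than A2, whose phenol ring is deactivated by the acyl group, so over-oxidation to quinoid products is expected. The trimethoxyphenyl ring and the diketone enol are oxidisable in the same potential range.
- The 3-hydroxy-2-methoxy pattern of A2 is the less accessible isomer of its series and requires differentiating two adjacent oxygens.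
- Comparison: Alternative 1 is better in step count and avoids organolithium chemistry. The chosen plan fixes every ring A position by bond construction rather than by partition of a cation, and runs no oxidation on the electron-rich system.

Alternative 2: Ring B would be built by cutting C2'–C3' and C5'–C6'. A chromon-2-yl vinamidinium salt, 2-(5,6-dimethoxy-4-oxo-4H-chromen-2-yl)-1,3-bis(dimethylamino)trimethinium hexafluorophosphate A4, would condense with 1,3-dimethoxypropan-2-one A5 under KOt-Bu. Both amino groups are lost and the product is the phenol 2-(4-hydroxy-3,5-dimethoxyphenyl)-5,6-dimethoxy-4H-chromen-4-one A3. O-Methylation of A3 then gives 15.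
- Merits: the three-plus-three annulation suits the local symmetry of ring B, since both partners are symmetric and no regiochemical question arises. The 4'-phenol of A3 and the late ring construction would serve analogue work on ring B, and no carbene is involved.
- Weak points: the key step is spent on the one ring that can be bought intact. The real difficulty (ring A pattern and ring C) must be solved first by conventional means to reach 5,6-dimethoxy-2-methyl-4H-chromen-4-one A6, the likely source of A4. Compound A6 already contains the whole ring A problem.
- C2 of the chromone is a Michael acceptor, more so when it carries the cationic vinamidinium of A4. The base, the enolate of A5 and the liberated secondary amine can all add there and open ring C. A5 is an alpha-alkoxy ketone prone to self-condensation.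
- The route through A6, A4 and A3 would be longer than the chosen one.
- Comparison: Alternative 2 is better for varying ring B. The chosen plan is convergent with the commercial ring B building block 7 and directs its key step at ring C.

Alternative 3: Ring A would be built on a preformed arylpyranone by cutting C6–C7 and C7–C8. 3-(2-Methoxyacetyl)-2-methyl-6-(3,4,5-trimethoxyphenyl)-4H-pyran-4-one A8 would condense with N,N-dimethylformamide dimethyl acetal A9. The acetal carbon of A9 supplies C7: it would bond to the vinylogous methyl group (C8) and to the methylene of the methoxyacetyl group (C6). Aromatisation would give 5-hydroxy-6-methoxy-2-(3,4,5-trimethoxyphenyl)-4H-chromen-4-one A7. Methylation of the chelated C5 phenol of A7 would give 15.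
- Merits: the contiguous 5,6-dioxygenation with free C7 and C8 follows from the carbon skeleton, with no low-temperature organometallic step, and A9 is a cheap one-carbon reagent.
- Weak points: A8 is a tricarbonyl compound whose synthesis is not shorter than that of the target. 3-Acylpyranones can ring-open and reclose with exchange of ring and side-chain carbonyls.
- A8 has several acidic sites. The first condensation with A9 turns one carbon nucleophile into an enaminone, a poor electrophile for the second C–C bond, so forcing conditions are likely, under which the liberated amine can open the pyranone.
- The chelated 5-hydroxyl of A7 needs a separate, forcing methylation.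
- Comparison: Alternative 3 matches or beats the chosen plan on ring A regiocontrol. The chosen plan starts ring A from the commercial phenol 1 and reaches its key-step substrate in five steps.

Key step: step 6

Remark: cerosilin B is taken as 5,6,3',4',5'-pentamethoxyflavone, which has no stereocentre. Adduct 12 is chiral, forms as a racemate with the cis ring fusion a fused cyclopropane must have, and loses both centres on opening.

## Route

Step 1
Reactants: 1 3,4-dimethoxyphenol
Product: 2 1,2-dimethoxy-4-(methoxymethoxy)benzene
Conditions: NaH, MOMCl, THF, 0 °C → rt
Reagents that add atoms: chloromethyl methyl ether (MOMCl), COCCl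
Why: Williamson-type O-alkylation of the sodium phenoxide by the reactive chloromethyl ether; the methoxymethyl ether is installed because it is the strongest director for the next step and is removable with mild acid.

Step 2
Reactants: 2 1,2-dimethoxy-4-(methoxymethoxy)benzene; 3 methyl chloroformate
Product: 5 methyl 2,3-dimethoxy-6-(methoxymethoxy)benzoate, via aryllithium 4 (not isolated)
Conditions: n-BuLi, TMEDA, THF, 0 °C; then added to ClCO2Me (3 equiv), THF, −78 °C
Reagents that add atoms: none
Why: Directed ortho-metalation: the position between the acetal oxygen and the adjacent methoxy group is acidified and chelated by both, so lithiation should occur there and not at the singly flanked positions. Inverse addition of 4 to excess chloroformate at low temperature suppresses a second addition to the new ester, which its two ortho substituents also hinder.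

Step 3
Reactants: 5 methyl 2,3-dimethoxy-6-(methoxymethoxy)benzoate
Product: 6 methyl 6-hydroxy-2,3-dimethoxybenzoate
Conditions: HCl (conc.), MeOH, 45 °C
Reagents that add atoms: none
Why: Acid-catalysed acetal exchange with methanol removes the methoxymethyl group as dimethoxymethane; the methyl ester is unchanged in methanol and aryl methyl ethers need far stronger acid.

Step 4
Reactants: 6 methyl 6-hydroxy-2,3-dimethoxybenzoate; 7 3,4,5-trimethoxybenzyl chloride
Product: 8 methyl 2,3-dimethoxy-6-[(3,4,5-trimethoxybenzyl)oxy]benzoate
Conditions: K2CO3, DMF, 60 °C
Reagents that add atoms: none
Why: Williamson ether synthesis: the potassium phenoxide displaces chloride from an unhindered, electron-rich primary benzylic chloride (SN2) in a dipolar aprotic solvent, and carbonate does not attack the hindered ester.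

Step 5
Reactants: 8 methyl 2,3-dimethoxy-6-[(3,4,5-trimethoxybenzyl)oxy]benzoate
Product: 10 3-(tert-butyldimethylsilyloxy)-4,5-dimethoxy-2-(3,4,5-trimethoxyphenyl)-1-benzofuran, via lithium benzofuran-3-olate 9 (not isolated)
Conditions: LiN(i-Pr)2 (2.2 equiv), THF, −78 → 0 °C; then TBSCl, DMPU, −78 °C → rt, under argon
Reagents that add atoms: tert-butyldimethylsilyl chloride (TBSCl), CC(C)(C)[Si](C)(C)Cl
Why: Intramolecular Claisen-type (Dieckmann-like) acylation, a reaction type established for O-benzylated salicylate esters and salicylonitriles: the amide base removes a benzylic ether proton, helped by lithium coordination to the ortho ester, the carbanion closes the five-membered ring (5-exo-trig), and the second equivalent of base gives the aromatic enolate 9, which drives the sequence. O-Silylation of 9 in the same flask gives the aromatic benzofuran and avoids handling the protonated form of 9, which autoxidises at C2.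

Step 6
Reactants: 10 3-(tert-butyldimethylsilyloxy)-4,5-dimethoxy-2-(3,4,5-trimethoxyphenyl)-1-benzofuran; 11 bromoform
Product: 14 3-bromo-5,6-dimethoxy-2-(3,4,5-trimethoxyphenyl)-4H-chromen-4-one, via dibromocyclopropane adduct 12 (not isolated), via 4-siloxyflavylium bromide 13 (not isolated)
Conditions: CHBr3 (3 equiv), KOt-Bu (4 equiv), toluene–hexane, −20 °C → rt
Reagents that add atoms: none
Why: Proposed new method: dibromocarbene, made from 11 and KOt-Bu, is an electrophile and should add to the C2–C3 bond of 10, a doubly oxygen-substituted enol ether and the most nucleophilic pi bond in the molecule, to give the gem-dibromocyclopropane 12. In 12 the endo bromide ionises with concerted disrotatory opening of the shared C2–C3 bond (cyclopropyl-to-allyl cation electrocyclic opening); the allyl cation here is the aromatic 4-siloxyflavylium ion 13, so opening is expected below room temperature, and bromide or tert-butoxide then removes the silyl group from oxygen to leave the C4 carbonyl of 14. The closest known reaction types are the dihalocarbene ring expansion of cyclic silyl enol ethers to 2-halocycloalk-2-enones and the Ciamician–Dennstedt carbon insertion into indoles; neither has been shown on a 3-siloxybenzofuran. Ring C is not closed by a cyclisation: it arises by one-carbon enlargement of the furan ring, the inserted carbon becoming C3 with new bonds to C2 and C4 while the old C2–C3 bond breaks. No stereocentre is formed in 14; the two ring-fusion centres of 12 are transient and lost on opening. The step needs chemoselectivity for the enol ether over the two electron-rich arenes, which dihalocarbenes do not attack under these conditions, and needs the silyl ether to outlast the base until the carbene has added, for which the bulky tert-butyldimethylsilyl group, the non-polar solvent and the low temperature are chosen; the direction of opening is fixed because only the bond opposite the CBr2 carbon can break.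

Step 7
Reactants: 14 3-bromo-5,6-dimethoxy-2-(3,4,5-trimethoxyphenyl)-4H-chromen-4-one
Product: 15 cerosilin B (5,6-dimethoxy-2-(3,4,5-trimethoxyphenyl)-4H-chromen-4-one)
Conditions: Pd(PPh3)4 (5 mol %), HCO2Na, DMF, 90 °C
Reagents that add atoms: none
Why: Palladium-catalysed hydrodehalogenation with formate: zerovalent palladium inserts into the C3–Br bond (3-bromochromones are competent cross-coupling partners), formate replaces bromide and loses CO2 to give a palladium hydride, and reductive elimination forms C3–H. The medium is close to neutral and free of strong nucleophiles, so the pyranone and the peri methoxy group should be untouched.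

## Compound list

1 | 3,4-dimethoxyphenol | COc1ccc(O)cc1OC | starting material
2 | 1,2-dimethoxy-4-(methoxymethoxy)benzene | COCOc1ccc(OC)c(OC)c1 | intermediate
3 | methyl chloroformate | COC(=O)Cl | starting material
4 | [2,3-dimethoxy-6-(methoxymethoxy)phenyl]lithium | [Li]c1c(OCOC)ccc(OC)c1OC | intermediate (not isolated)
5 | methyl 2,3-dimethoxy-6-(methoxymethoxy)benzoate | COCOc1ccc(OC)c(OC)c1C(=O)OC | intermediate
6 | methyl 6-hydroxy-2,3-dimethoxybenzoate | COC(=O)c1c(O)ccc(OC)c1OC | intermediate
7 | 3,4,5-trimethoxybenzyl chloride (5-(chloromethyl)-1,2,3-trimethoxybenzene) | COc1cc(CCl)cc(OC)c1OC | starting material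
8 | methyl 2,3-dimethoxy-6-[(3,4,5-trimethoxybenzyl)oxy]benzoate | COC(=O)c1c(OCc2cc(OC)c(OC)c(OC)c2)ccc(OC)c1OC | intermediate
9 | lithium 4,5-dimethoxy-2-(3,4,5-trimethoxyphenyl)-1-benzofuran-3-olate | [Li+].[O-]c1c(-c2cc(OC)c(OC)c(OC)c2)oc2ccc(OC)c(OC)c12 | intermediate (not isolated)
10 | 3-(tert-butyldimethylsilyloxy)-4,5-dimethoxy-2-(3,4,5-trimethoxyphenyl)-1-benzofuran | COc1ccc2oc(-c3cc(OC)c(OC)c(OC)c3)c(O[Si](C)(C)C(C)(C)C)c2c1OC | intermediate
11 | bromoform | BrC(Br)Br | starting material
12 | 1,1-dibromo-6b-(tert-butyldimethylsilyloxy)-5,6-dimethoxy-1a-(3,4,5-trimethoxyphenyl)-1a,6b-dihydro-1H-cyclopropa[b][1]benzofuran (racemic, cis-fused) | COc1ccc2OC3(c4cc(OC)c(OC)c(OC)c4)C(Br)(Br)C3(O[Si](C)(C)C(C)(C)C)c2c1OC | intermediate (not isolated)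
13 | 3-bromo-4-(tert-butyldimethylsilyloxy)-5,6-dimethoxy-2-(3,4,5-trimethoxyphenyl)chromenylium bromide | COc1cc(-c2[o+]c3ccc(OC)c(OC)c3c(O[Si](C)(C)C(C)(C)C)c2Br)cc(OC)c1OC.[Br-] | intermediate (not isolated)
14 | 3-bromo-5,6-dimethoxy-2-(3,4,5-trimethoxyphenyl)-4H-chromen-4-one | COc1cc(-c2oc3ccc(OC)c(OC)c3c(=O)c2Br)cc(OC)c1OC | intermediate
15 | cerosilin B (5,6-dimethoxy-2-(3,4,5-trimethoxyphenyl)-4H-chromen-4-one) | COc1cc(-c2cc(=O)c3c(OC)c(OC)ccc3o2)cc(OC)c1OC | target

## Step count and least certain steps

Total step count: 7. Longest linear sequence: 7 steps (1 to 15); compounds 3, 7 and 11 enter as purchased reagents.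

**Step 6 (key step, proposed new method).** Most likely failures:
- Loss of the silyl group to tert-butoxide before the carbene has added, after which the free enolate is alkylated at C2 or oxidised.
- Consumption of the carbene by the base because addition to the hindered, tetrasubstituted bond (flanked by the C4 methoxy group and ring B) is slow.
- Conjugate attack of tert-butoxide at C2 of 14 with opening of the pyranone.

Within the same disconnection the first remedy would be a base-free carbene source, thermolysis of PhHgCBr3 in benzene.

The fallback uses known chemistry and leaves the ring enlargement aside. It sets out from 2, which is lithiated to 4 as in step 2 and quenched with N-methoxy-N-methylacetamide to give 1-[2,3-dimethoxy-6-(methoxymethoxy)phenyl]ethan-1-one F1. HCl in methanol removes the acetal to give 1-(6-hydroxy-2,3-dimethoxyphenyl)ethan-1-one F2. Claisen–Schmidt condensation of F2 with 3,4,5-trimethoxybenzaldehyde (KOH, ethanol) gives the chalcone (E)-1-(6-hydroxy-2,3-dimethoxyphenyl)-3-(3,4,5-trimethoxyphenyl)prop-2-en-1-one F3. Oxidative cyclisation of F3 with catalytic I2 in DMSO at 120 °C returns to the route at 15.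

**Step 5.** Most likely failures:
- [1,2]-Wittig rearrangement of the alpha-aryloxybenzyl carbanion (aryl migration from oxygen to carbon).
- Slow deprotonation of the electron-rich benzylic position.
- Oxidation of enolate 9 by traces of oxygen, or incomplete silylation of its hindered oxygen.

The fallback replaces the ether carbanion by a stabilised one and sets out from 6. Methyl 2-bromo-2-(3,4,5-trimethoxyphenyl)acetate F4 (racemic) would be made from methyl (3,4,5-trimethoxyphenyl)acetate by bromination of its silyl ketene acetal (LiN(SiMe3)2, Me3SiCl, then NBS). Alkylation of 6 with F4 (K2CO3, DMF) gives methyl 2,3-dimethoxy-6-[2-methoxy-2-oxo-1-(3,4,5-trimethoxyphenyl)ethoxy]benzoate F5. Saponification (KOH, aqueous methanol, reflux) gives 6-[carboxy(3,4,5-trimethoxyphenyl)methoxy]-2,3-dimethoxybenzoic acid F6. The classical cyclisation of such diacids in Ac2O with NaOAc at reflux, with loss of CO2, gives the enol acetate 4,5-dimethoxy-2-(3,4,5-trimethoxyphenyl)-1-benzofuran-3-yl acetate F7. Two equivalents of MeLi in THF cleave F7 to the enolate, which returns to the route at 9 and is silylated to 10 as in step 5.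

**Step 2.** Most likely failures: a second addition of 4 to the ester just formed, giving a diaryl ketone, and partial lithiation at the position ortho to the acetal only. The fallback sets out from 2, which is lithiated to 4 as before and quenched with CO2, which cannot over-add, to give 2,3-dimethoxy-6-(methoxymethoxy)benzoic acid F8. O-Alkylation of the carboxylate (MeI, K2CO3, DMF) returns to the route at 5.

**Step 7.** Most likely failures: slow oxidative addition at the fully substituted C3, or reduction of the C2–C3 double bond by the palladium hydride. The fallback changes the mechanism from hydride transfer to electron transfer: zinc dust in acetic acid at 60 °C reduces the alpha-bromo enone without a metal hydride. It sets out from 14 and returns at 15. No new compound is made on this path, hence the entry F0.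

## Further compounds

F1 | step 6 | 1-[2,3-dimethoxy-6-(methoxymethoxy)phenyl]ethan-1-one | COCOc1ccc(OC)c(OC)c1C(C)=O
F2 | step 6 | 1-(6-hydroxy-2,3-dimethoxyphenyl)ethan-1-one | COc1ccc(O)c(C(C)=O)c1OC
F3 | step 6 | (E)-1-(6-hydroxy-2,3-dimethoxyphenyl)-3-(3,4,5-trimethoxyphenyl)prop-2-en-1-one | COc1ccc(O)c(C(=O)/C=C/c2cc(OC)c(OC)c(OC)c2)c1OC
F4 | step 5 | methyl 2-bromo-2-(3,4,5-trimethoxyphenyl)acetate (racemic) | COC(=O)C(Br)c1cc(OC)c(OC)c(OC)c1
F5 | step 5 | methyl 2,3-dimethoxy-6-[2-methoxy-2-oxo-1-(3,4,5-trimethoxyphenyl)ethoxy]benzoate (racemic) | COC(=O)C(Oc1ccc(OC)c(OC)c1C(=O)OC)c1cc(OC)c(OC)c(OC)c1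
F6 | step 5 | 6-[carboxy(3,4,5-trimethoxyphenyl)methoxy]-2,3-dimethoxybenzoic acid (racemic) | OC(=O)C(Oc1ccc(OC)c(OC)c1C(=O)O)c1cc(OC)c(OC)c(OC)c1
F7 | step 5 | 4,5-dimethoxy-2-(3,4,5-trimethoxyphenyl)-1-benzofuran-3-yl acetate | CC(=O)Oc1c(-c2cc(OC)c(OC)c(OC)c2)oc2ccc(OC)c(OC)c12
F8 | step 2 | 2,3-dimethoxy-6-(methoxymethoxy)benzoic acid | COCOc1ccc(OC)c(OC)c1C(=O)O
F0 | step 7 | none | none
A1 | alternative 1 | 6-hydroxy-5-methoxy-2-(3,4,5-trimethoxyphenyl)-4H-chromen-4-one | COc1cc(-c2cc(=O)c3c(OC)c(O)ccc3o2)cc(OC)c1OC
A2 | alternative 1 | 1-(3-hydroxy-2-methoxyphenyl)-3-(3,4,5-trimethoxyphenyl)propane-1,3-dione | COc1cc(C(=O)CC(=O)c2cccc(O)c2OC)cc(OC)c1OC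
A3 | alternative 2 | 2-(4-hydroxy-3,5-dimethoxyphenyl)-5,6-dimethoxy-4H-chromen-4-one | COc1cc(-c2cc(=O)c3c(OC)c(OC)ccc3o2)cc(OC)c1O
A4 | alternative 2 | 2-(5,6-dimethoxy-4-oxo-4H-chromen-2-yl)-1,3-bis(dimethylamino)trimethinium hexafluorophosphate | CN(C)C=C(C=[N+](C)C)c1cc(=O)c2c(OC)c(OC)ccc2o1.F[P-](F)(F)(F)(F)F
A5 | alternative 2 | 1,3-dimethoxypropan-2-one | COCC(=O)COC
A6 | alternative 2 | 5,6-dimethoxy-2-methyl-4H-chromen-4-one | Cc1cc(=O)c2c(OC)c(OC)ccc2o1
A7 | alternative 3 | 5-hydroxy-6-methoxy-2-(3,4,5-trimethoxyphenyl)-4H-chromen-4-one | COc1ccc2oc(-c3cc(OC)c(OC)c(OC)c3)cc(=O)c2c1O
A8 | alternative 3 | 3-(2-methoxyacetyl)-2-methyl-6-(3,4,5-trimethoxyphenyl)-4H-pyran-4-one | COCC(=O)c1c(C)oc(-c2cc(OC)c(OC)c(OC)c2)cc1=O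
A9 | alternative 3 | N,N-dimethylformamide dimethyl acetal | COC(OC)N(C)C
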